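Substrate came in equal portions here, and I reckoned the rate at which it passed on, as a share of the charge per minute.

common to all: partner 1.16 M

| charge | substrate | remark | time |
|---|---|---|---|
| larch | 0.97 M (in portions, 4) | run made earlier; portions every 15 s |  |
| maple | 2 M (in portions, 4) | run made earlier; portions every 15 s |  |
| Saturday's | 0.80 M (in portions, 4) | the portions of substrate follow each other after 15 s, the first at the start | 25 min |
| Monday's | 1.2 M (in portions, 4) | the portions of substrate follow each other after 15 s, the first at the start | 25 min |
| Tuesday's | 1.5 M (in portions, 4) | the portions of substrate follow each other after 15 s, the first at the start | 25 min |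

| run | time / min | open intermediate / % | target / % |
|---|---|---|---|
| larch | 4.00 | 27.9 | 1.8 |
| larch | 8.00 | 45.0 | 6.7 |
| larch | 12.0 | 55.3 | 13.4 |
| larch | 15.0 | 60.3 | 16.3 |
| larch | 20.0 | 66.7 | 16.3 |
| larch | 25.0 | 72.1 | 18.8 |
| maple | 1.50 | 9.7 | 0 |
| maple | 5.00 | 33.6 | 1.0 |
| maple | 8.00 | 43.1 | 5.7 |
| maple | 15.0 | 62.7 | 14.4 |
| maple | 20.0 | 70.2 | 14.1 |
| maple | 25.0 | 73.4 | 15.1 |

(readings scatter by 1 percentage point)

- what may be going on: 2 second intermediate -> homo product; partner -> second intermediate; substrate -> open intermediate; open intermediate + second intermediate <-> target
- "hardly changes" means that all values lie within two and a half points (for a concentration: within two and a half percent of the largest)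

- [open intermediate] at the end for Saturday's, Monday's, Tuesday's, in this order
- the shape of the row from first to last (rises all the way / rises, then falls / falls all the way / hardly changes / falls, then rises)

Open intermediate plus target counts what had passed. At the last reading that was 90.9 % in the larch run and 88.5 % in the maple run, whose charge was about twice the larch charge. A share that stays put as the charge changes is the mark of a first-order step, so I took the mean, 89.7 %. A portion waited 22.5 s on average, which left 24.6 min of effective time. Over that time the passing constant, the first-order rate constant that gives the fraction of the present substrate passing per minute, came to 0.0923 min⁻¹, and with the whole charge counted as added at the mean delay, this was also the starting rate per unit of charge.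

Two things held the gain of open intermediate below that rate. The loss of substrate brought it down to 10.3 % of its starting value by the end, so I replaced the curve by its mean, 0.0364 min⁻¹, which is 0.394 of the start. Target then took a share of 0.189 of what had passed, leaving 0.0295 min⁻¹ for open intermediate. Over the effective time that gives 72.8 % of the charge, which is no test of the mean, since this reckoning returns the middle of the two last readings of open intermediate, 72.1 % and 73.4 %. Those readings lie 1.3 percentage points apart against a scatter of 1 point, so I held this share for the asked charges, although Saturday's charge lies below the larch charge. My row was 0.582 M, 0.873 M and 1.09 M, rising with the charge.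

The forecast gave 0.56 M, 0.86 M and 1.09 M, below mine on Saturday's and Monday's, and said “The row rises all the way.”

The flasks gave 0.578 M, 0.876 M and 1.10 M, and the row rises all the way.

    2 second intermediate → homo product (k = 0.00100 M⁻¹ s⁻¹)
    partner → second intermediate (k = 0.00140 s⁻¹)
    substrate → open intermediate (k = 0.00160 s⁻¹)
    open intermediate + second intermediate ⇌ target (K = 0.640 M⁻¹, k = 0.00350 M⁻¹ s⁻¹)

Saturday's flask ended with 9.41 % of its substrate left, and the passing constant puts that remainder at 10.3 %. On Tuesday's flask, at 12.5 min, the passing constant leaves 32.7 % of the charge as substrate, and the flask held 31.2 %.

(The numbers in the tables are calculated for substances that don't exist; the scatter is artificial.)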